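| flask | substrate | coupling partner | temperature | remark | time |
|---|---|---|---|---|---|
| east | 1.6 M | 1.52 M | 5 °C | the very flask that is asked about, followed so far |  |
| north-east | 1.6 M | 1.52 M | −10 °C | run made earlier |  |
| flask | 1.6 M | 1.52 M | 5 °C |  | 8.0 d |

| run | time / d | target / % | substrate / % |
|---|---|---|---|
| east | 0.625 | 1.2 | 97.9 |
| east | 1.67 | 5.1 | 80.8 |
| east | 3.00 | 13.3 | 36.6 |
| east | 5.00 | 16.5 | 8.1 |
| north-east | 1.25 | 0 | 99.9 |
| north-east | 4.00 | 0.4 | 97.0 |
| north-east | 6.00 | 2.8 | 90.3 |
| north-east | 10.0 | 9.1 | 61.6 |

(scatter of a reading: 0.5 percentage points)

- green: change nothing and wait 8.0 d more
- red: at 8.0 d add coupling partner, 50.0% of the amount charged, then wait 8.0 d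
- teal: at 8.0 d take out 90% of the target then present, then wait 8.0 d
- violet: at 8.0 d raise the temperature by 20 K, then wait 8.0 d

- percentages count the substrate that a species holds: one side product counts as two
- target that was removed still counts
- on the list of suspects stand: substrate + coupling partner + by-product -> target + 2 by-product; substrate + coupling partner -> target + by-product; substrate + target -> side product; target <-> isomer of the product
- additions bring no volume worth counting

* target, in percent of the substrate first charged, at 8.0 d
* the option that brings most further target ("none" if no option brings more than 2 percentage points) (green / red / teal / violet / none)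
* target present, with what was taken out counted in, in percent of the substrate first charged, after teal
* target present, with what was taken out counted in, in percent of the substrate first charged, after violet

The rate constants of the suspects reach the east flask partly as a ratio: the making steps and the step to side product each carry [substrate], so between these three steps [substrate] and the clock cancel from the yield on the margin, but target <-> isomer of the product carries no [substrate], and if that step runs, neither cancels from the balance of target. Between 3.00 d and 5.00 d the east run reads 0.112: target gained per substrate lost, the instantaneous selectivity m. Frozen there, the 8.1% of substrate standing at 5.00 d is worth 0.91 percentage points more target, so the reckoning here puts the east flask near 17.4% at 8.0 d.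

Is one number enough? Across temperature the readings allow it: at 61.6% of substrate the north-east run holds 9.1% of target and the east run, interpolated, 8.66%, a gap smaller than the scatter of 0.5 points. Along the east run it is not constant, since the earlier interval reads 0.186, more than m. And m cannot see what might return: at 5.00 d the east run holds 75.4% as neither substrate nor target, unsplit between side product and isomer of the product. Green and red feed on substrate, so their reckoned gain stays below the mark of 2 points. Teal and violet can pass it by drawing on isomer, so isomer is the species to watch.

The forecast gives 16.9% (15.8% to 18%), best option none, 17.4% after teal and 17% after violet, holding that “The data need no isomerisation, though they cannot exclude a slow one”.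

    substrate + coupling partner + by-product → target + 2 by-product (k = 5.80 × 10⁻⁴ L² mol⁻² min⁻¹, Ea = 57.0 kJ mol⁻¹)
    substrate + coupling partner → target + by-product (k = 6.44 × 10⁻⁶ L mol⁻¹ min⁻¹, Ea = 75.0 kJ mol⁻¹)
    substrate + target → side product (k = 8.64 × 10⁻⁴ L mol⁻¹ min⁻¹, Ea = 60.0 kJ mol⁻¹)
    target ⇌ isomer of the product (K = 1.10, k = 0.00194 min⁻¹, Ea = 96.0 kJ mol⁻¹, ΔH = −62.0 kJ mol⁻¹)
    (constants at 5 °C)

The flask gives 15.9% at 8.0 d; violet brings the most further target, 12 points, reaching 28.1%, and teal reaches 23.6%. At 8.00 d the flask holds 17.5% of isomer of the product beside 15.9% of target. With 0.88% of substrate left, m gives 0.099 points more, and green brings 0.043 points.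

For the same charge read at 50 h, with 67.0% of substrate, m reckoned back from the flask's 15.9% gives 8.49% of target. The computed neighbour holds 8.17%.

The readings stem from a simulated flask with made-up constants, and the scatter is random.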